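**Plan**

- Numbering follows the atom order of the target SMILES: ring A = lactone C5/O6/C7/C9/C10, ring B = C9–C13 + C29, ring C = C13/C14/C15/C16/C25/C29, ring D = lactone C15/C16/C17/O22/C23, two-carbon bridge C26–C27 (O28 on C27).
- Cuts: both enol lactones at C7–C9 and C15–C23 (CO insertion, closing O6–C7 and O22–C23) and at C5–C10 and C16–C17 (C-acylation), back to a tricyclic C9,C15-diketone; then C26–C27; then C13–C14 and C25–C29.
- Enabling feature: seen from bridgehead C14, C27 is placed and oxidised like a carboxyl carbon, and C26 on C25 like the CH2 of a CH2CO2R arm, so the C26–C27 bond is what an ester condensation between the para positions C14 and C25 of ring C produces.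
- Forward: ring C is annulated onto cyclohexenone (ring B) by a Diels–Alder reaction, the bicyclo[2.2.2]octene is closed by Dieckmann bridging (the extra ester on C26 later leaves as CO2), and rings A and D are made together by acylation, triflation and carbonylative lactonisation.
- Stereochemistry: C13, C14, C25 and C29 arise all-cis in one catalyst-controlled endo cycloaddition; C27 is set by a thermodynamically controlled ketone reduction; both Z-butylidenes by the lactonisation.

Key step: step 10

Assumption: by the usual α-C–H···O binding model for enones, the (S)-configured oxazaborolidinium cation is taken to leave the Si face at C2/C3 of cyclohex-2-enone open; should the sense prove opposite, the (R)-catalyst is used and nothing else changes.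

**Route**

Step 1
Reactants: 1 methyl acetoacetate; 2 3-(benzyloxy)propanal
Product: 4 methyl 7-(benzyloxy)-5-hydroxy-3-oxoheptanoate (racemic carbinol), via dilithio methyl acetoacetate 3 (not isolated)
Conditions: LiN(i-Pr)2 (LDA, 2.1 equiv), THF, 0 °C; then 2, −78 °C; aq. NH4Cl
Reagents that add atoms: none
Why: Aldol addition of the acetoacetate dianion, whose more basic terminal carbon is the one that attacks the aldehyde; the carbinol centre is removed in step 2, so its configuration does not matter.

Step 2
Reactants: 4 methyl 7-(benzyloxy)-5-hydroxy-3-oxoheptanoate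
Product: 6 methyl (4E)-7-(benzyloxy)-3-oxohept-4-enoate, via the C5 mesylate 5 (not isolated)
Conditions: MsCl, Et3N (3 equiv), CH2Cl2, 0 °C → rt
Reagents that add atoms: none
Why: Mesylation followed by E1cB elimination through the ketone enolate should give the conjugated enone, the E geometry being the thermodynamic one.

Step 3
Reactants: 6 methyl (4E)-7-(benzyloxy)-3-oxohept-4-enoate
Product: 7 methyl (2Z,4E)-7-(benzyloxy)-3-[(triisopropylsilyl)oxy]hepta-2,4-dienoate
Conditions: TIPSOTf, Et3N, CH2Cl2, 0 °C
Reagents that add atoms: triisopropylsilyl trifluoromethanesulfonate, CC(C)[Si](C(C)C)(C(C)C)OS(=O)(=O)C(F)(F)F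
Why: Soft enolisation and O-silylation of the β-keto ester (silyl enol ether formation); silylation of the internally chelated enol should place ester and silyloxy group cis (2Z), which puts the ester on the outside of the s-cis diene.

Step 4
Reactants: 7 methyl (2Z,4E)-7-(benzyloxy)-3-[(triisopropylsilyl)oxy]hepta-2,4-dienoate; 8 cyclohex-2-en-1-one
Product: 9 methyl (1S,4S,4aS,8aS)-4-[2-(benzyloxy)ethyl]-5-oxo-2-[(triisopropylsilyl)oxy]-1,4,4a,5,6,7,8,8a-octahydronaphthalene-1-carboxylate (all-cis; C1 = C14, C4 = C25, C4a = C29, C5 = C9, C8a = C13)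
Conditions: (S)-3,3-diphenyl-1-(o-tolyl)tetrahydropyrrolo[1,2-c][1,3,2]oxazaborole (o-tolyl CBS oxazaborolidine, 20 mol %), Tf2NH (18 mol %), CH2Cl2, −78 → −20 °C
Reagents that add atoms: none
Why: Catalytic enantioselective Diels–Alder reaction with the enone activated as its chiral oxazaborolidinium complex: the 2-silyloxy group and the alkyl group on C25 both make C14 the nucleophilic diene terminus, so C14 bonds to the enone β-carbon (C13) and C25 to the α-carbon (C29); the endo transition state places the two outside diene substituents cis to the enone ring (all-cis C13, C14, C25, C29); and the catalyst leaves only the Si face at C2/C3 of 8 open, which fixes the absolute configuration.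

Step 5
Reactants: 9 all-cis Diels–Alder adduct
Product: 10 C9 ethylene ketal of 9 (spiro-1,3-dioxolane at C9; configuration unchanged)
Conditions: (TMSOCH2)2, TMSOTf (5 mol %), CH2Cl2, −78 → −40 °C; then pyridine
Reagents that add atoms: 1,2-bis(trimethylsilyloxy)ethane, C[Si](C)(C)OCCO[Si](C)(C)C
Why: Ketalisation under aprotic Noyori conditions at low temperature masks the C9 ketone, which would otherwise enolise and compete in step 10, without epimerising C29 or protonating the silyl enol ether.

Step 6
Reactants: 10 C9 ethylene ketal
Product: 11 primary alcohol (2-hydroxyethyl arm on C25)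
Conditions: H2 (1 atm), Pd/C (10 wt %), EtOAc, rt
Reagents that add atoms: none
Why: Hydrogenolysis of the benzyl ether; the hindered trisubstituted TIPS enol ether, the ketal and the ester are not expected to react at 1 atm.

Step 7
Reactants: 11 primary alcohol
Product: 12 aldehyde (2-oxoethyl arm on C25)
Conditions: Dess–Martin periodinane, pyridine, CH2Cl2, 0 °C → rt
Reagents that add atoms: none
Why: Dess–Martin oxidation under buffered, non-aqueous conditions that should leave the silyl enol ether and the ketal untouched.

Step 8
Reactants: 12 aldehyde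
Product: 13 carboxylic acid (carboxymethyl arm on C25)
Conditions: NaClO2, NaH2PO4, 2-methyl-2-butene (excess), t-BuOH/H2O, 0 °C
Reagents that add atoms: sodium chlorite, [Na+].[O-]Cl=O
Why: Pinnick oxidation; the excess of 2-methyl-2-butene scavenges HOCl before it can chlorinate the enol ether, and the short exposure to the weakly acidic buffer should be tolerated by the TIPS enol ether and the dioxolane.

Step 9
Reactants: 13 carboxylic acid
Product: 14 all-cis diester (CO2Me on C14, CH2CO2Me on C25, TIPS enol ether C15=C16, dioxolane at C9)
Conditions: TMSCHN2, MeOH/toluene, 0 °C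
Reagents that add atoms: (trimethylsilyl)diazomethane, C[Si](C)(C)C=[N+]=[N-]
Why: Methyl ester formation with (trimethylsilyl)diazomethane under neutral conditions, so that no base touches C14 before the key step.

Step 10
Reactants: 14 all-cis diester
Product: 16 bicyclo[2.2.2]octene β-keto ester (enol form; C27 enol, CO2Me on C26, TIPS enol ether C15=C16, dioxolane at C9), via potassium enolate 15 (not isolated)
Conditions: KOt-Bu (1.2 equiv), THF, 0 °C → rt; aq. NH4Cl
Reagents that add atoms: none
Why: Dieckmann condensation: the enolate carbon C26 of the acetate arm on C25 adds to the ester carbonyl C27 on C14, methoxide leaves, and the new β-keto ester is deprotonated at C26 to the potassium enolate 15, which removes it from all equilibria. The closest known reaction is the Dieckmann bridging of cis-1,4-disubstituted cyclohexane diesters to bicyclo[2.2.2]octanones. The closure is a 6-(enolexo)-exo-trig attack that forms the six-membered ring C14–C27–C26–C25–C29–C13 (equally C14–C27–C26–C25–C16–C15) and with it the bicyclo[2.2.2]octene. No stereocentre is created: C14 and C25 become bridgeheads whose configuration is dictated by the cis placement of the two arms from step 4, and only the cis isomer can bridge. The selectivity needed is C26→C27 over the reverse mode (C14 carbanion onto the arm carbonyl) and over reversible enolisation at C14; it is thermodynamic, because only the C26–C27 product has an acidic C–H between two carbonyls, whereas the reverse product, with a bridgehead C14 that cannot be enolised, reverts by retro-Claisen and the open isomers re-equilibrate through the C14 dienolate. The bulky TIPS group and the use of little more than one equivalent of a hindered alkoxide keep the C15=C16 enol ether in place, and this enol ether in turn keeps C15 from becoming a ketone that would turn C14 into an unreactive β-keto ester enolate.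

Step 11
Reactants: 16 bicyclic β-keto ester
Product: 18 bicyclic ketone (C27=O, C26H2, TIPS enol ether C15=C16, dioxolane at C9), via lithium β-keto carboxylate 17 (not isolated)
Conditions: LiCl, H2O (2 equiv), DMSO, 130 °C
Reagents that add atoms: none
Why: Krapcho dealkoxycarbonylation: chloride demethylates the β-keto ester and carboxylate 17 loses CO2 through the C26=C27 enolate, which does not lie at a bridgehead, under neutral conditions that should spare ketal and TIPS enol ether.

Step 12
Reactants: 18 bicyclic ketone
Product: 19 (27S)-alcohol (OH on C27 on the side of the C15=C16 bridge)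
Conditions: SmI2 (2.5 equiv), THF/MeOH, 0 °C → rt
Reagents that add atoms: none
Why: Single-electron ketone reduction with SmI2, which should give the more stable carbinol: the oxygen on C27 settles next to the C15=C16 bridge and away from C12, which points straight at C27 from the C13–C29 bridge, so C27 takes the configuration of the target (a hydride reagent attacking from the open alkene side would give the other epimer).

Step 13
Reactants: 19 (27S)-alcohol
Product: 20 hydroxy diketone (C9=O, C15=O, C27–OH)
Conditions: 1 M HCl, THF, rt
Reagents that add atoms: water, O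
Why: Acid hydrolysis of the dioxolane and of the silyl enol ether frees both ketones; the β-hydroxy ketone cannot dehydrate because C14 is a bridgehead, and C29 stays cis because a six-membered ring cannot be trans-fused onto the eclipsed C13–C29 bridge.

Step 14
Reactants: 20 hydroxy diketone
Product: 21 O28-TBS ether of 20
Conditions: TBSOTf, 2,6-lutidine, CH2Cl2, −78 °C
Reagents that add atoms: tert-butyldimethylsilyl trifluoromethanesulfonate, CC(C)(C)[Si](C)(C)OS(=O)(=O)C(F)(F)F
Why: Silyl ether formation; blocking O28 prevents its acylation in step 15 and a base-induced retro-aldol cleavage of the C14–C27 bond.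

Step 15
Reactants: 21 TBS-protected diketone
Product: 22 bis(β-diketone) (pentanoyl on C10 and on C16; drawn as the C9=C10 and C15=C16 enols)
Conditions: pentanoyl chloride (2.6 equiv), MgBr2·OEt2, i-Pr2NEt, CH2Cl2, rt
Reagents that add atoms: pentanoyl chloride, CCCCC(=O)Cl
Why: Twofold C-acylation of ketones by soft enolisation (magnesium enolate, acid chloride): C15 can enolise only towards C16 because C14 is a bridgehead, and C9 is acylated at C10 and not at the hindered methine C29, since only the C10 product is held as a chelated diketonate.

Step 16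
Reactants: 22 bis(β-diketone)
Product: 23 bis(enol triflate) (OTf on C9 with C9=C10 and on C15 with C15=C16; pentanoyl on C10 and C16)
Conditions: Tf2O (2.3 equiv), i-Pr2NEt, CH2Cl2, −78 °C
Reagents that add atoms: trifluoromethanesulfonic anhydride, O=S(=O)(OS(=O)(=O)C(F)(F)F)C(F)(F)F
Why: Enol triflate formation from 1,3-diketones; sulfonylation is expected at the ring oxygens on C9 and C15 because 2-acylcycloalkanones react through their endocyclic enols, which leaves both pentanoyl groups as ketones.

Step 17
Reactants: 23 bis(enol triflate)
Product: 24 O28-TBS ether of the target (both (Z)-butylidene lactones in place)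
Conditions: PdCl2(PPh3)2 (10 mol %), Et3N (4 equiv), CO (5 atm), DMF, 80 °C
Reagents that add atoms: carbon monoxide, [C-]#[O+]
Why: Twofold palladium-catalysed carbonylative lactonisation of β-sulfonyloxy enones: zerovalent palladium inserts into each C–OTf bond, CO insertion gives acylpalladium groups on C9 and C15 (new carbons C7 and C23), and the enol oxygen of the neighbouring pentanoyl ketone closes each five-membered lactone, the Z-butylidene being the isomer that keeps the propyl chain away from C11H2 and from C25–H.

Step 18
Reactants: 24 O28-TBS ether of the target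
Product: 25 target CNP0289078.1 ((13S,14S,25R,27S,29R), both butylidenes Z)
Conditions: HF·pyridine, pyridine, THF, 0 °C → rt
Reagents that add atoms: none
Why: Fluoride-mediated silyl ether cleavage under buffered, weakly acidic conditions that the base-sensitive enol lactones should tolerate.

**Compound list**

1 | methyl acetoacetate | CC(=O)CC(=O)OC | starting material
2 | 3-(benzyloxy)propanal | O=CCCOCc1ccccc1 | starting material
3 | dilithio dianion of methyl acetoacetate (not isolated) | [Li+].[Li+].C=C([O-])C=C([O-])OC | intermediate
4 | methyl 7-(benzyloxy)-5-hydroxy-3-oxoheptanoate (racemic at C5) | COC(=O)CC(=O)CC(O)CCOCc1ccccc1 | intermediate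
5 | methyl 7-(benzyloxy)-5-(mesyloxy)-3-oxoheptanoate (racemic, not isolated) | COC(=O)CC(=O)CC(OS(C)(=O)=O)CCOCc1ccccc1 | intermediate
6 | methyl (4E)-7-(benzyloxy)-3-oxohept-4-enoate | COC(=O)CC(=O)/C=C/CCOCc1ccccc1 | intermediate
7 | methyl (2Z,4E)-7-(benzyloxy)-3-[(triisopropylsilyl)oxy]hepta-2,4-dienoate | COC(=O)/C=C(\O[Si](C(C)C)(C(C)C)C(C)C)/C=C/CCOCc1ccccc1 | intermediate
8 | cyclohex-2-en-1-one | O=C1C=CCCC1 | starting material
9 | methyl (1S,4S,4aS,8aS)-4-[2-(benzyloxy)ethyl]-5-oxo-2-[(triisopropylsilyl)oxy]-1,4,4a,5,6,7,8,8a-octahydronaphthalene-1-carboxylate (all-cis adduct) | O=C1CCC[C@@H]2[C@H](C(=O)OC)C(O[Si](C(C)C)(C(C)C)C(C)C)=C[C@H](CCOCc3ccccc3)[C@H]12 | intermediate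
10 | C9 ethylene ketal of 9 (spiro-dioxolane; ring stereocentres as in 9) | O1CCOC12CCC[C@@H]3[C@H](C(=O)OC)C(O[Si](C(C)C)(C(C)C)C(C)C)=C[C@H](CCOCc4ccccc4)[C@H]23 | intermediate
11 | primary alcohol (2-hydroxyethyl on C25; otherwise as 10) | O1CCOC12CCC[C@@H]3[C@H](C(=O)OC)C(O[Si](C(C)C)(C(C)C)C(C)C)=C[C@H](CCO)[C@H]23 | intermediate
12 | aldehyde (2-oxoethyl on C25) | O1CCOC12CCC[C@@H]3[C@H](C(=O)OC)C(O[Si](C(C)C)(C(C)C)C(C)C)=C[C@H](CC=O)[C@H]23 | intermediate
13 | carboxylic acid (carboxymethyl on C25) | O1CCOC12CCC[C@@H]3[C@H](C(=O)OC)C(O[Si](C(C)C)(C(C)C)C(C)C)=C[C@H](CC(=O)O)[C@H]23 | intermediate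
14 | all-cis diester (CO2Me on C14, CH2CO2Me on C25, C15 TIPS enol ether, C9 dioxolane) | O1CCOC12CCC[C@@H]3[C@H](C(=O)OC)C(O[Si](C(C)C)(C(C)C)C(C)C)=C[C@H](CC(=O)OC)[C@H]23 | intermediate
15 | potassium enolate of 16 (not isolated) | O1CCOC12CCC[C@@H]3[C@H]4C(O[Si](C(C)C)(C(C)C)C(C)C)=C[C@H](C(C(=O)OC)=C4[O-])[C@H]23.[K+] | intermediate
16 | bicyclo[2.2.2]octene β-keto ester, enol form (C27 enol, CO2Me on C26) | O1CCOC12CCC[C@@H]3[C@H]4C(O[Si](C(C)C)(C(C)C)C(C)C)=C[C@H](C(C(=O)OC)=C4O)[C@H]23 | intermediate
17 | lithium β-keto carboxylate, enol form (not isolated) | O1CCOC12CCC[C@@H]3[C@H]4C(O[Si](C(C)C)(C(C)C)C(C)C)=C[C@H](C(C(=O)[O-])=C4O)[C@H]23.[Li+] | intermediate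
18 | bicyclic ketone (C27=O, C26H2, C15 TIPS enol ether, C9 dioxolane) | O1CCOC12CCC[C@@H]3[C@H]4C(O[Si](C(C)C)(C(C)C)C(C)C)=C[C@H](CC4=O)[C@H]23 | intermediate
19 | (27S)-alcohol (OH on C27 syn to the C15=C16 bridge) | O1CCOC12CCC[C@@H]3[C@H]4C(O[Si](C(C)C)(C(C)C)C(C)C)=C[C@H](C[C@@H]4O)[C@H]23 | intermediate
20 | hydroxy diketone (C9=O, C15=O, C27–OH) | O=C1CCC[C@@H]2[C@H]3C(=O)C[C@H](C[C@@H]3O)[C@H]12 | intermediate
21 | O28-TBS ether of 20 | O=C1CCC[C@@H]2[C@H]3C(=O)C[C@H](C[C@@H]3O[Si](C)(C)C(C)(C)C)[C@H]12 | intermediate
22 | bis(β-diketone), pentanoyl on C10 and C16, drawn as ring enols | OC1=C(C(=O)CCCC)CC[C@@H]2[C@H]3C(O)=C(C(=O)CCCC)[C@H](C[C@@H]3O[Si](C)(C)C(C)(C)C)[C@H]12 | intermediate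
23 | bis(enol triflate), OTf on C9 and C15 | O=S(=O)(OC1=C(C(=O)CCCC)CC[C@@H]2[C@H]3C(OS(=O)(=O)C(F)(F)F)=C(C(=O)CCCC)[C@H](C[C@@H]3O[Si](C)(C)C(C)(C)C)[C@H]12)C(F)(F)F | intermediate
24 | O28-TBS ether of the target | CCC/C=C1\OC(=O)C2=C1CC[C@@H]1[C@H]3C4=C(/C(=C/CCC)OC4=O)[C@H](C[C@@H]3O[Si](C)(C)C(C)(C)C)[C@H]21 | intermediate
25 | CNP0289078.1, (13S,14S,25R,27S,29R), both butylidenes Z | CCC/C=C1\OC(=O)C2=C1CC[C@@H]1[C@H]3C4=C(/C(=C/CCC)OC4=O)[C@H](C[C@@H]3O)[C@H]21 | target

**Step count and risks**

Total: 18 steps. Longest linear sequence: 18 steps, from methyl acetoacetate (1); 2 and 8 are bought.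

Steps most likely to fail:

1. Step 4. The ester on C14 lowers the nucleophilicity of the diene terminus that must attack first. The cycloaddition may be too slow for the catalyst to survive, may stop after the first bond (conjugate addition without ring closure), or may proceed with poor facial selectivity. Fallback, from 7 and 8 back to 9: the two components are combined without catalyst under high pressure (about 12 kbar, CH2Cl2, room temperature). This should give the racemic endo adduct, that is 9 together with its mirror image, the (1R,4R,4aR,8aR)-adduct F1. The enantiomers are separated by preparative HPLC on a chiral stationary phase, and 9 re-enters the route at step 5.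

2. Step 10. The dienolate formed by reversible deprotonation at C14 may lose or transfer its silyl group, which would drain material into a C15 keto ester enolate that cannot bridge; or ring closure may simply be slower than these side reactions. Fallback, from 13 back to 18: the acid is converted with N-hydroxypyridine-2-thione, DCC and DMAP into the Barton ester F2. Irradiation of F2 in the presence of CHI3 removes CO2 and gives the primary iodide F3, with iodine on C26. SmI2/HMPA in THF then turns C26 into an organosamarium that adds to the C27 ester (intramolecular nucleophilic acyl substitution). This forms the same C26–C27 bond and the same ring without any base and gives ketone 18 directly, so that steps 9 to 11 are bypassed.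

3. Step 17. Two carbonylations and two captures by an enol oxygen must all succeed on one molecule. A stalled second oxidative addition, capture of an acylpalladium by adventitious water, or incomplete enolisation of a pentanoyl ketone would leave mixtures. Fallback, from 23 back to 24: twofold methoxycarbonylation (Pd(OAc)2, dppp, Et3N, CO, MeOH/DMF) gives the bis(methyl ester) F4. Saponification (LiOH, THF/H2O) gives the bis(γ-keto acid) F5. Acid-catalysed cyclodehydration (p-TsOH, toluene, reflux), the classical route from γ-keto acids to (Z)-alkylidene butenolides, then returns 24.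

**Further compounds**

F1 | step 4 | (1R,4R,4aR,8aR)-enantiomer of adduct 9 | O=C1CCC[C@H]2[C@@H](C(=O)OC)C(O[Si](C(C)C)(C(C)C)C(C)C)=C[C@@H](CCOCc3ccccc3)[C@@H]12
F2 | step 10 | Barton ester of acid 13 (2-thioxopyridin-1(2H)-yl ester of the C25 acetic acid arm) | O1CCOC12CCC[C@@H]3[C@H](C(=O)OC)C(O[Si](C(C)C)(C(C)C)C(C)C)=C[C@H](CC(=O)ON4C=CC=CC4=S)[C@H]23
F3 | step 10 | primary iodide (iodomethyl group on C25, iodine on C26; otherwise as 14 without the arm ester) | O1CCOC12CCC[C@@H]3[C@H](C(=O)OC)C(O[Si](C(C)C)(C(C)C)C(C)C)=C[C@H](CI)[C@H]23
F4 | step 17 | bis(methyl ester) (CO2Me on C9 and C15, pentanoyl on C10 and C16, O28-TBS) | COC(=O)C1=C(C(=O)CCCC)CC[C@@H]2[C@H]3C(C(=O)OC)=C(C(=O)CCCC)[C@H](C[C@@H]3O[Si](C)(C)C(C)(C)C)[C@H]12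
F5 | step 17 | bis(γ-keto acid), open form (CO2H on C9 and C15, pentanoyl on C10 and C16, O28-TBS) | OC(=O)C1=C(C(=O)CCCC)CC[C@@H]2[C@H]3C(C(=O)O)=C(C(=O)CCCC)[C@H](C[C@@H]3O[Si](C)(C)C(C)(C)C)[C@H]12
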